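Everything rests on cutting ring C between C2 and C3. In the target, C2–H lies between the ring oxygen O1 and the electron-rich ring B, and C3 lies next to the C4 carbonyl. C3 can therefore be a rhodium carbene and C2 a benzylic ether CH2. In one operation a chiral dirhodium catalyst inserts C3 into a C2–H bond, closes the six-membered ring C and sets C2. The precursor is an open, achiral α-diazoketone: fully substituted ring A bearing COCHN2 and, ortho to it, the ring B benzyl ether. The 3-hydroxyl then enters trans to ring B by enolate oxidation, and a single desilylation ends the route.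

Key step: step 12

Assumption: the ligand enantiomer can be chosen to deliver the 2S product in step 12; a test run shows the sense of induction, and both hands of Rh2(PTTL)4 are available from the corresponding tert-leucine.

Abbreviations: TBS = tert-butyldimethylsilyl; prenyl = 3-methylbut-2-enyl.

Step 1
Reactants: 1 2-methoxyresorcinol (2-methoxybenzene-1,3-diol)
Product: 2 1,3-bis(TBS-oxy)-2-methoxybenzene
Conditions: TBSCl, imidazole, DMF, rt
Reagents that add atoms: TBSCl, CC(C)(C)[Si](C)(C)Cl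
Why: Imidazole-promoted silylation of both phenols; silyl ethers carry no C–H bond next to oxygen that could compete in step 12, and all of them fall in one fluoride step.

Step 2
Reactants: 2 1,3-bis(TBS-oxy)-2-methoxybenzene
Product: 4 3,5-bis(TBS-oxy)-4-methoxyphenol, via aryl pinacol boronate 3 (not isolated)
Conditions: [Ir(OMe)(cod)]2 (cat.), dtbpy, B2pin2, THF, 80 °C; then Oxone, acetone/H2O, rt
Reagents that add atoms: B2pin2, CC1(C)OB(OC1(C)C)B1OC(C)(C)C(C)(C)O1; Oxone (active component KHSO5), [K+].[O-]S(=O)(=O)OO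
Why: Sterically governed iridium-catalysed C–H borylation takes the only C–H bond without an ortho substituent (para to OMe), and oxidation of the C–B bond in the same flask should give the phenol (one-pot borylation/oxidation).

Step 3
Reactants: 5 2-methylbut-3-en-2-ol
Product: 6 tert-butyl 2-methylbut-3-en-2-yl carbonate
Conditions: n-BuLi, THF, –78 to 0 °C; Boc2O
Reagents that add atoms: Boc2O, CC(C)(C)OC(=O)OC(=O)OC(C)(C)C
Why: Acylation of the lithium alkoxide with Boc2O gives the mixed carbonate, the usual precursor of a π-prenyl palladium complex.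

Step 4
Reactants: 4 3,5-bis(TBS-oxy)-4-methoxyphenol; 6 tert-butyl 2-methylbut-3-en-2-yl carbonate
Product: 7 1,3-bis(TBS-oxy)-2-methoxy-5-(2-methylbut-3-en-2-yloxy)benzene
Conditions: Pd(PPh3)4 (cat.), THF, 0 °C
Reagents that add atoms: none
Why: Decarboxylative Tsuji–Trost O-allylation, in which zerovalent palladium ionises 6, the released tert-butoxide deprotonates 4, and at low temperature the phenoxide attacks the more substituted allyl terminus to give the tertiary ether.

Step 5
Reactants: 7 1,3-bis(TBS-oxy)-2-methoxy-5-(2-methylbut-3-en-2-yloxy)benzene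
Product: 8 3,5-bis(TBS-oxy)-4-methoxy-2-prenylphenol
Conditions: toluene, 110 °C
Reagents that add atoms: none
Why: The aromatic Claisen rearrangement ([3,3]) turns the 1,1-dimethylallyl ether into a linear prenyl group at one of two equivalent ortho positions, so only one regioisomer can form.

Step 6
Reactants: 8 3,5-bis(TBS-oxy)-4-methoxy-2-prenylphenol
Product: 9 4,6-bis(TBS-oxy)-2-hydroxy-5-methoxy-3-prenylbenzaldehyde
Conditions: MgCl2, Et3N, (CH2O)n, MeCN, reflux
Reagents that add atoms: paraformaldehyde (as formaldehyde), C=O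
Why: Casnati–Skattebøl ortho-formylation, in which the magnesium phenoxide delivers formaldehyde to the only free ring position and a second formaldehyde takes up hydride, under conditions that leave the prenyl group and the hindered silyl ethers alone.

Step 7
Reactants: 10 2,5-dihydroxybenzaldehyde
Product: 11 2,5-bis(TBS-oxy)benzaldehyde
Conditions: TBSCl, imidazole, DMF, rt
Reagents that add atoms: TBSCl, CC(C)(C)[Si](C)(C)Cl
Why: Standard phenol silylation gives ring B the same protecting group as ring A.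

Step 8
Reactants: 11 2,5-bis(TBS-oxy)benzaldehyde
Product: 12 [2,5-bis(TBS-oxy)phenyl]methanol
Conditions: NaBH4, MeOH/THF, 0 °C
Reagents that add atoms: none
Why: Borohydride reduction of the aldehyde at low temperature with a short reaction time limits silyl migration from the ortho phenol oxygen.

Step 9
Reactants: 9 4,6-bis(TBS-oxy)-2-hydroxy-5-methoxy-3-prenylbenzaldehyde; 12 [2,5-bis(TBS-oxy)phenyl]methanol
Product: 13 2-{[2,5-bis(TBS-oxy)phenyl]methoxy}-4,6-bis(TBS-oxy)-5-methoxy-3-prenylbenzaldehyde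
Conditions: PPh3, DIAD, THF, 0 °C to rt
Reagents that add atoms: none
Why: Mitsunobu etherification of the acidic, hydrogen-bonded phenol with a primary benzylic alcohol runs under neutral conditions, avoids phenoxide-induced silyl scrambling and fixes which ortho oxygen becomes O1.

Step 10
Reactants: 13 2-{[2,5-bis(TBS-oxy)phenyl]methoxy}-4,6-bis(TBS-oxy)-5-methoxy-3-prenylbenzaldehyde
Product: 14 2-{[2,5-bis(TBS-oxy)phenyl]methoxy}-4,6-bis(TBS-oxy)-5-methoxy-3-prenylbenzoic acid
Conditions: NaClO2, NaH2PO4, 2-methylbut-2-ene (large excess), t-BuOH/THF/H2O, rt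
Reagents that add atoms: sodium chlorite, [Na+].[O-]Cl=O
Why: Pinnick oxidation is selective for the aldehyde, and the excess alkene scavenger shields the prenyl group and ring B from hypochlorous acid.

Step 11
Reactants: 14 2-{[2,5-bis(TBS-oxy)phenyl]methoxy}-4,6-bis(TBS-oxy)-5-methoxy-3-prenylbenzoic acid
Product: 16 1-(2-{[2,5-bis(TBS-oxy)phenyl]methoxy}-4,6-bis(TBS-oxy)-5-methoxy-3-prenylphenyl)-2-diazoethan-1-one, via acid chloride 15 (not isolated)
Conditions: 1-chloro-N,N,2-trimethylprop-1-en-1-amine, CH2Cl2, 0 °C; then CH2N2 (excess), Et2O, 0 °C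
Reagents that add atoms: 1-chloro-N,N,2-trimethylprop-1-en-1-amine, CC(C)=C(Cl)N(C)C; diazomethane, C=[N+]=[N-]
Why: The α-chloroenamine makes the acid chloride without free HCl, and acylation of diazomethane (first stage of the Arndt–Eistert sequence) gives the terminal diazoketone, the second equivalent of diazomethane taking up HCl.

Step 12
Reactants: 16 1-(2-{[2,5-bis(TBS-oxy)phenyl]methoxy}-4,6-bis(TBS-oxy)-5-methoxy-3-prenylphenyl)-2-diazoethan-1-one
Product: 17 (2S)-2-[2,5-bis(TBS-oxy)phenyl]-5,7-bis(TBS-oxy)-6-methoxy-8-prenylchroman-4-one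
Conditions: Rh2(PTTL)4 (dirhodium tetrakis[N-phthaloyl-tert-leucinate], 1 mol %; the antipode that furnishes the 2S product), 4 Å MS, toluene, 0 °C, slow addition of 16
Reagents that add atoms: none
Why: The catalyst expels N2 from 16 to give an electrophilic rhodium-bound carbene at C3, which inserts into one of the two enantiotopic C2–H bonds of the O1–CH2–ring B ether through a three-centre, hydride-transfer-like transition state (intramolecular carbene C–H insertion). The closest known reaction type is the cyclisation of 2-alkoxyphenyl α-diazoketones to 2-substituted chroman-4-ones with chiral dirhodium carboxylates. Ring C closes as a six-membered ring by a 1,6-insertion, because the atom in the place of the usual 1,5-insertion is O1 itself and bears no hydrogen. C2 is the only new stereocenter and is controlled by the chiral pocket of the four N-phthaloyl-tert-leucinate ligands, which selects one of the two hydrogens, the insertion itself going with retention at carbon. The step needs site selectivity and preference over oxonium ylide formation with [1,2]-benzyl shift: the C2–H bonds are the only ones activated by both an ether oxygen and an electron-rich arene, O5 carries a silyl group without an α-C–H bond, and the prenyl alkene sits meta to the acyl group and out of reach. The two ortho substituents twist the carbonyl out of the plane of ring A, which holds the carbene over the OCH2 group and away from the in-plane lone pair of the crowded, weakly basic O1.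

Step 13
Reactants: 17 (2S)-2-[2,5-bis(TBS-oxy)phenyl]-5,7-bis(TBS-oxy)-6-methoxy-8-prenylchroman-4-one
Product: 19 (2R,3R)-2-[2,5-bis(TBS-oxy)phenyl]-5,7-bis(TBS-oxy)-3-hydroxy-6-methoxy-8-prenylchroman-4-one, via sodium enolate 18 (not isolated)
Conditions: NaHMDS, THF, –78 °C; 2-(phenylsulfonyl)-3-phenyloxaziridine, –78 °C; AcOH quench at –78 °C
Reagents that add atoms: NaHMDS, C[Si](C)(C)[N-][Si](C)(C)C.[Na+]; 2-(phenylsulfonyl)-3-phenyloxaziridine, O=S(=O)(c1ccccc1)N1OC1c1ccccc1
Why: Davis enolate hydroxylation, in which kinetic enolate formation at –78 °C keeps ring C closed, the oxaziridine leaves the prenyl alkene untouched and oxygen is delivered to the C3 face anti to the C2 aryl group, setting the 2,3-trans (3R) configuration that is also the thermodynamically preferred one.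

Step 14
Reactants: 19 (2R,3R)-2-[2,5-bis(TBS-oxy)phenyl]-5,7-bis(TBS-oxy)-3-hydroxy-6-methoxy-8-prenylchroman-4-one
Product: 20 (2R,3R)-2-(2,5-dihydroxyphenyl)-3,5,7-trihydroxy-6-methoxy-8-prenylchroman-4-one (target)
Conditions: TBAF/AcOH (1:1), THF, 0 °C, under argon
Reagents that add atoms: none
Why: Fluoride cleaves the four aryl silyl ethers while the acetic acid buffer keeps the phenols protonated, so that neither C3 enolisation nor opening of ring C through a ring B quinone methide should scramble C2 or C3, and the prenyl group is inert.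

Compound list
1 | 2-methoxyresorcinol | COc1c(O)cccc1O | starting material
2 | 1,3-bis(TBS-oxy)-2-methoxybenzene | COc1c(O[Si](C)(C)C(C)(C)C)cccc1O[Si](C)(C)C(C)(C)C | intermediate
3 | 2-[3,5-bis(TBS-oxy)-4-methoxyphenyl]-4,4,5,5-tetramethyl-1,3,2-dioxaborolane | COc1c(O[Si](C)(C)C(C)(C)C)cc(B2OC(C)(C)C(C)(C)O2)cc1O[Si](C)(C)C(C)(C)C | intermediate
4 | 3,5-bis(TBS-oxy)-4-methoxyphenol | COc1c(O[Si](C)(C)C(C)(C)C)cc(O)cc1O[Si](C)(C)C(C)(C)C | intermediate
5 | 2-methylbut-3-en-2-ol | C=CC(C)(C)O | starting material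
6 | tert-butyl 2-methylbut-3-en-2-yl carbonate | C=CC(C)(C)OC(=O)OC(C)(C)C | intermediate
7 | 1,3-bis(TBS-oxy)-2-methoxy-5-(2-methylbut-3-en-2-yloxy)benzene | COc1c(O[Si](C)(C)C(C)(C)C)cc(OC(C)(C)C=C)cc1O[Si](C)(C)C(C)(C)C | intermediate
8 | 3,5-bis(TBS-oxy)-4-methoxy-2-prenylphenol | COc1c(O[Si](C)(C)C(C)(C)C)cc(O)c(CC=C(C)C)c1O[Si](C)(C)C(C)(C)C | intermediate
9 | 4,6-bis(TBS-oxy)-2-hydroxy-5-methoxy-3-prenylbenzaldehyde | COc1c(O[Si](C)(C)C(C)(C)C)c(C=O)c(O)c(CC=C(C)C)c1O[Si](C)(C)C(C)(C)C | intermediate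
10 | 2,5-dihydroxybenzaldehyde | O=Cc1cc(O)ccc1O | starting material
11 | 2,5-bis(TBS-oxy)benzaldehyde | O=Cc1cc(O[Si](C)(C)C(C)(C)C)ccc1O[Si](C)(C)C(C)(C)C | intermediate
12 | [2,5-bis(TBS-oxy)phenyl]methanol | OCc1cc(O[Si](C)(C)C(C)(C)C)ccc1O[Si](C)(C)C(C)(C)C | intermediate
13 | 2-{[2,5-bis(TBS-oxy)phenyl]methoxy}-4,6-bis(TBS-oxy)-5-methoxy-3-prenylbenzaldehyde | COc1c(O[Si](C)(C)C(C)(C)C)c(C=O)c(OCc2cc(O[Si](C)(C)C(C)(C)C)ccc2O[Si](C)(C)C(C)(C)C)c(CC=C(C)C)c1O[Si](C)(C)C(C)(C)C | intermediate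
14 | corresponding benzoic acid | COc1c(O[Si](C)(C)C(C)(C)C)c(C(=O)O)c(OCc2cc(O[Si](C)(C)C(C)(C)C)ccc2O[Si](C)(C)C(C)(C)C)c(CC=C(C)C)c1O[Si](C)(C)C(C)(C)C | intermediate
15 | corresponding benzoyl chloride | COc1c(O[Si](C)(C)C(C)(C)C)c(C(=O)Cl)c(OCc2cc(O[Si](C)(C)C(C)(C)C)ccc2O[Si](C)(C)C(C)(C)C)c(CC=C(C)C)c1O[Si](C)(C)C(C)(C)C | intermediate
16 | α-diazoketone (aryl COCHN2) | COc1c(O[Si](C)(C)C(C)(C)C)c(C(=O)C=[N+]=[N-])c(OCc2cc(O[Si](C)(C)C(C)(C)C)ccc2O[Si](C)(C)C(C)(C)C)c(CC=C(C)C)c1O[Si](C)(C)C(C)(C)C | intermediate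
17 | (2S)-2-[2,5-bis(TBS-oxy)phenyl]-5,7-bis(TBS-oxy)-6-methoxy-8-prenylchroman-4-one | COc1c(O[Si](C)(C)C(C)(C)C)c(CC=C(C)C)c2c(c1O[Si](C)(C)C(C)(C)C)C(=O)C[C@@H](c1cc(O[Si](C)(C)C(C)(C)C)ccc1O[Si](C)(C)C(C)(C)C)O2 | intermediate
18 | sodium C3–C4 enolate of 17 (2S) | COc1c(O[Si](C)(C)C(C)(C)C)c(CC=C(C)C)c2c(c1O[Si](C)(C)C(C)(C)C)C([O-])=C[C@@H](c1cc(O[Si](C)(C)C(C)(C)C)ccc1O[Si](C)(C)C(C)(C)C)O2.[Na+] | intermediate
19 | (2R,3R)-2-[2,5-bis(TBS-oxy)phenyl]-5,7-bis(TBS-oxy)-3-hydroxy-6-methoxy-8-prenylchroman-4-one | COc1c(O[Si](C)(C)C(C)(C)C)c(CC=C(C)C)c2c(c1O[Si](C)(C)C(C)(C)C)C(=O)[C@H](O)[C@@H](c1cc(O[Si](C)(C)C(C)(C)C)ccc1O[Si](C)(C)C(C)(C)C)O2 | intermediate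
20 | (2R,3R)-2-(2,5-dihydroxyphenyl)-3,5,7-trihydroxy-6-methoxy-8-prenylchroman-4-one | COc1c(O)c(CC=C(C)C)c2c(c1O)C(=O)[C@H](O)[C@@H](c1cc(O)ccc1O)O2 | target

Total step count: 14. Longest linear sequence: 11 steps (steps 1, 2, 4, 5, 6, 9, 10, 11, 12, 13, 14).

Steps most likely to fail

Step 12. The carbene may be diverted to the lone pair of O1, followed by a [1,2]-benzyl shift. The insertion may also become stepwise, with hydride transfer first, which would erode the discrimination between the two enantiotopic C2–H bonds. The fallback moves stereocontrol from the ring closure to a kinetic resolution.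
- Setting out from 16, the same C2–C3 closure is run with achiral Rh2(esp)2 in CH2Cl2 to give the racemic flavanone F1.
- Asymmetric transfer hydrogenation with Cp*RhCl[(R,R)-TsDPEN] and HCO2H/Et3N in EtOAc, a known resolution of prenylated flavanones, should reduce the 2R enantiomer faster to the (2R,4R)-cis-flavan-4-ol F2.
- F2 is removed by chromatography, and the unreacted 2S ketone is 17, where the route is rejoined.

Step 13. The enolate may open ring C by retro-oxa-Michael expulsion of the O1 phenoxide, with loss of the C2 configuration on reclosure. The enolate may also add to the sulfonimine by-product. The fallback avoids any metal enolate.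
- Setting out from 17, soft enolisation with TBSOTf/Et3N in CH2Cl2 at 0 °C gives the 4-silyloxy-2H-chromene F3.
- Rubottom-type oxidation of F3 with the same N-sulfonyloxaziridine under neutral conditions (CHCl3, 50 °C) should spare the prenyl alkene and attack anti to ring B. With silyl migration it gives the 3-O-TBS ether F4.
- The conditions of step 14 then remove all five silyl groups, and the route is rejoined at 20.

Step 11. Acylation of diazomethane at a carbonyl flanked by two ortho substituents may be slow, and traces of acid may cleave the electron-rich benzyl ether. The fallback builds the diazo group by diazo transfer instead of acylation.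
- Setting out from 13, MeMgBr in THF at –78 °C gives the secondary carbinol F5.
- DMP oxidation of F5 gives the methyl ketone F6.
- LiHMDS and 2,2,2-trifluoroethyl trifluoroacetate give the trifluoroacetyl ketone F7, used crude.
- MsN3, Et3N and H2O in MeCN (detrifluoroacetylative diazo transfer) convert F7 to 16, where the route is rejoined.

Further compounds
F1 | step 12 | racemic 2-[2,5-bis(TBS-oxy)phenyl]-5,7-bis(TBS-oxy)-6-methoxy-8-prenylchroman-4-one | COc1c(O[Si](C)(C)C(C)(C)C)c(CC=C(C)C)c2c(c1O[Si](C)(C)C(C)(C)C)C(=O)CC(c1cc(O[Si](C)(C)C(C)(C)C)ccc1O[Si](C)(C)C(C)(C)C)O2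
F2 | step 12 | (2R,4R)-2-[2,5-bis(TBS-oxy)phenyl]-5,7-bis(TBS-oxy)-6-methoxy-8-prenylchroman-4-ol | COc1c(O[Si](C)(C)C(C)(C)C)c(CC=C(C)C)c2c(c1O[Si](C)(C)C(C)(C)C)[C@H](O)C[C@H](c1cc(O[Si](C)(C)C(C)(C)C)ccc1O[Si](C)(C)C(C)(C)C)O2
F3 | step 13 | (2S)-2-[2,5-bis(TBS-oxy)phenyl]-4,5,7-tris(TBS-oxy)-6-methoxy-8-prenyl-2H-chromene | COc1c(O[Si](C)(C)C(C)(C)C)c(CC=C(C)C)c2c(c1O[Si](C)(C)C(C)(C)C)C(O[Si](C)(C)C(C)(C)C)=C[C@@H](c1cc(O[Si](C)(C)C(C)(C)C)ccc1O[Si](C)(C)C(C)(C)C)O2
F4 | step 13 | (2R,3R)-2-[2,5-bis(TBS-oxy)phenyl]-3,5,7-tris(TBS-oxy)-6-methoxy-8-prenylchroman-4-one | COc1c(O[Si](C)(C)C(C)(C)C)c(CC=C(C)C)c2c(c1O[Si](C)(C)C(C)(C)C)C(=O)[C@H](O[Si](C)(C)C(C)(C)C)[C@@H](c1cc(O[Si](C)(C)C(C)(C)C)ccc1O[Si](C)(C)C(C)(C)C)O2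
F5 | step 11 | 1-(2-{[2,5-bis(TBS-oxy)phenyl]methoxy}-4,6-bis(TBS-oxy)-5-methoxy-3-prenylphenyl)ethan-1-ol (racemic carbinol) | COc1c(O[Si](C)(C)C(C)(C)C)c(C(C)O)c(OCc2cc(O[Si](C)(C)C(C)(C)C)ccc2O[Si](C)(C)C(C)(C)C)c(CC=C(C)C)c1O[Si](C)(C)C(C)(C)C
F6 | step 11 | 1-(2-{[2,5-bis(TBS-oxy)phenyl]methoxy}-4,6-bis(TBS-oxy)-5-methoxy-3-prenylphenyl)ethan-1-one | COc1c(O[Si](C)(C)C(C)(C)C)c(C(C)=O)c(OCc2cc(O[Si](C)(C)C(C)(C)C)ccc2O[Si](C)(C)C(C)(C)C)c(CC=C(C)C)c1O[Si](C)(C)C(C)(C)C
F7 | step 11 | 1-(2-{[2,5-bis(TBS-oxy)phenyl]methoxy}-4,6-bis(TBS-oxy)-5-methoxy-3-prenylphenyl)-4,4,4-trifluorobutane-1,3-dione | COc1c(O[Si](C)(C)C(C)(C)C)c(C(=O)CC(=O)C(F)(F)F)c(OCc2cc(O[Si](C)(C)C(C)(C)C)ccc2O[Si](C)(C)C(C)(C)C)c(CC=C(C)C)c1O[Si](C)(C)C(C)(C)C
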